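**Plan**
- Retrosynthesis: the ring B quinone is taken back to its hydroquinone dipivalate. Ring C (the pyran ring) is then opened by cutting C2–C3 and O1–C8a together, which releases CH2=O and leaves an (E)-4-hydroxystilbene. The stilbene is cut at the aryl–vinyl bond C1'–C3 into a ring B aryl bromide and the ring A vinylphenol canolol.
- Forward: the ring B piece is made from 2,3-dimethoxy-1,4-benzoquinone (reduction, pivaloylation, bromination) and joined to canolol by a Mizoroki–Heck reaction. One annulation with formaldehyde then builds ring C onto ring A, and unmasking plus oxidation gives the quinone.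
- Enabling feature: the free C7–OH of ring A is para to C4a and flanked by the C6 and C8 methoxy groups. The stilbene is therefore a vinylogous phenol, nucleophilic at C3. The para-quinone methide that results is electrophilic at ring carbon C8a (beta to the C7 carbonyl), and C5 and C8a are equivalent, so no ring A position has to be oxidised beforehand.
- Stereochemistry: the only stereocentre, C3 (S), is set in the annulation by a chiral Brønsted acid. It is not touched afterwards, and base is avoided once the quinone is present, because C3–H is vinylogously acidic there.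
- Pivalates on ring B make that ring electron-poor and non-participating during the annulation.

Key step: step 5

Remark: the sense of induction of the chiral acid in step 5 cannot be predicted with certainty, so the catalyst antipode that gives the (S)-product is assigned in the first run; compounds 1 and 5 are taken as purchasable.

**Step 1**
Reactants: 1 2,3-dimethoxy-1,4-benzoquinone
Product: 3 2,3-dimethoxy-1,4-phenylene bis(2,2-dimethylpropanoate), via 2,3-dimethoxyhydroquinone 2 (not isolated)
Conditions: Na2S2O4, EtOAc/H2O, rt; organic layer dried; then PivCl, Et3N, DMAP (cat.), CH2Cl2, 0 °C to rt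
Reagents that add atoms: pivaloyl chloride, CC(C)(C)C(Cl)=O
Why: Dithionite reduction of the quinone followed by DMAP-catalysed O-acylation of both phenols (Schotten–Baumann-type esterification) should give the diester.

**Step 2**
Reactants: 3 2,3-dimethoxy-1,4-phenylene bis(2,2-dimethylpropanoate)
Product: 4 5-bromo-2,3-dimethoxy-1,4-phenylene bis(2,2-dimethylpropanoate)
Conditions: Br2 (1.05 equiv), NaOAc, AcOH, rt to 40 °C
Reagents that add atoms: bromine, BrBr
Why: Electrophilic aromatic bromination; the two free positions are equivalent and each is para to a methoxy group, so a single monobromide should form.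

**Step 3**
Reactants: 5 sinapic acid, (E)-3-(4-hydroxy-3,5-dimethoxyphenyl)prop-2-enoic acid
Product: 6 canolol, 4-ethenyl-2,6-dimethoxyphenol
Conditions: Et3N, DMF, 110 °C, BHT (trace)
Reagents that add atoms: none
Why: Base-promoted thermal decarboxylation of a 4-hydroxycinnamic acid through its para-quinone methide tautomer should give the 4-vinylphenol.

**Step 4**
Reactants: 4 5-bromo-2,3-dimethoxy-1,4-phenylene bis(2,2-dimethylpropanoate); 6 canolol
Product: 7 5-[(E)-2-(4-hydroxy-3,5-dimethoxyphenyl)ethenyl]-2,3-dimethoxy-1,4-phenylene bis(2,2-dimethylpropanoate)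
Conditions: Pd(OAc)2 (5 mol %), P(o-tol)3 (10 mol %), Et3N, DMF, 90 °C, BHT (trace), argon
Reagents that add atoms: none
Why: Mizoroki–Heck reaction; the aryl bromide adds oxidatively to zerovalent palladium, the aryl group is delivered to the terminal alkene carbon, and syn beta-hydride elimination should give the (E)-stilbene.

**Step 5**
Reactants: 7 5-[(E)-2-(4-hydroxy-3,5-dimethoxyphenyl)ethenyl]-2,3-dimethoxy-1,4-phenylene bis(2,2-dimethylpropanoate)
Product: 10 5-[(3S)-7-hydroxy-6,8-dimethoxy-3,4-dihydro-2H-chromen-3-yl]-2,3-dimethoxy-1,4-phenylene bis(2,2-dimethylpropanoate), via para-quinone methide alcohol 8 (not isolated), via dearomatised trienol 9 (not isolated)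
Conditions: (CH2O)n (3 equiv), confined chiral imino-imidodiphosphate Brønsted acid (5 mol %), CHCl3 (0.02 M), 5 Å MS, 0 °C to rt, argon
Reagents that add atoms: formaldehyde (used as paraformaldehyde), C=O
Why: Proposed new method: the chiral acid depolymerises and protonates formaldehyde, the stilbene attacks it through C3 as a vinylogous phenol (Prins-type C–C bond formation) to give para-quinone methide 8 with CH2OH on C3, the hydroxyl then adds to ring carbon C8a (attack at the methide carbon C4 would only give a strained, reversibly formed oxetane), and trienol 9 rearomatises by a proton shift from C8a to C4, so the event is a redox-neutral formal [4+2] annulation of the C3=C4–C4a=C8a unit with CH2=O. The closest known reaction types are the catalytic asymmetric intermolecular Prins reaction of aryl alkenes with paraformaldehyde under confined chiral Brønsted acids and the acid-induced conversion of 4-hydroxystyrenes into para-quinone methides by electrophilic attack at the beta carbon; what is new is capture of the quinone methide at a ring carbon. Ring C closes in a 6-exo-trig oxa-Michael mode, O adding to C8a of the C8=C8a enone bond. The C3 stereocentre is created in the C–C bond-forming step, where the confined chiral counteranion pairs with the developing cation and selects one face of the (E)-alkene. The step needs attack at C3 and not C4, which the free C7–OH (the strongest donor, para to C4a) should secure against the pivalate-deactivated ring B; it needs ring closure to outrun proton loss from C3, which a tight ion pair in a non-basic medium should favour; and it needs no choice between C5 and C8a, which are equivalent in the symmetric ring A.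

**Step 6**
Reactants: 10 5-[(3S)-7-hydroxy-6,8-dimethoxy-3,4-dihydro-2H-chromen-3-yl]-2,3-dimethoxy-1,4-phenylene bis(2,2-dimethylpropanoate)
Product: 12 5-[(3S)-7-hydroxy-6,8-dimethoxy-3,4-dihydro-2H-chromen-3-yl]-2,3-dimethoxycyclohexa-2,5-diene-1,4-dione, via hydroquinone 11 (not isolated)
Conditions: LiAlH4 (3 equiv), THF, 0 °C, argon; degassed 1 M HCl quench, extraction; then FeCl3 (2.2 equiv), MeCN/H2O, 0 °C
Reagents that add atoms: none
Why: Hydride cleavage of the two aryl pivalates keeps ring B at the hydroquinone level, and FeCl3 should then oxidise the electron-rich hydroquinone to the para-quinone much faster than the lone ring A phenol, with no base present that could epimerise C3.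

**Compound list**
1 | 2,3-dimethoxy-1,4-benzoquinone | COC1=C(OC)C(=O)C=CC1=O | starting material
2 | 2,3-dimethoxybenzene-1,4-diol (2,3-dimethoxyhydroquinone) | COc1c(O)ccc(O)c1OC | intermediate
3 | 2,3-dimethoxy-1,4-phenylene bis(2,2-dimethylpropanoate) | COc1c(OC(=O)C(C)(C)C)ccc(OC(=O)C(C)(C)C)c1OC | intermediate
4 | 5-bromo-2,3-dimethoxy-1,4-phenylene bis(2,2-dimethylpropanoate) | COc1c(OC(=O)C(C)(C)C)cc(Br)c(OC(=O)C(C)(C)C)c1OC | intermediate
5 | sinapic acid, (E)-3-(4-hydroxy-3,5-dimethoxyphenyl)prop-2-enoic acid | COc1cc(/C=C/C(=O)O)cc(OC)c1O | starting material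
6 | canolol, 4-ethenyl-2,6-dimethoxyphenol | C=Cc1cc(OC)c(O)c(OC)c1 | intermediate
7 | 5-[(E)-2-(4-hydroxy-3,5-dimethoxyphenyl)ethenyl]-2,3-dimethoxy-1,4-phenylene bis(2,2-dimethylpropanoate) | COc1cc(/C=C/c2cc(OC(=O)C(C)(C)C)c(OC)c(OC)c2OC(=O)C(C)(C)C)cc(OC)c1O | intermediate
8 | 5-[(2S)-1-(3,5-dimethoxy-4-oxocyclohexa-2,5-dien-1-ylidene)-3-hydroxypropan-2-yl]-2,3-dimethoxy-1,4-phenylene bis(2,2-dimethylpropanoate) (para-quinone methide alcohol) | COC1=CC(=C[C@H](CO)c2cc(OC(=O)C(C)(C)C)c(OC)c(OC)c2OC(=O)C(C)(C)C)C=C(OC)C1=O | intermediate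
9 | 5-[(3S)-7-hydroxy-6,8-dimethoxy-3,8a-dihydro-2H-chromen-3-yl]-2,3-dimethoxy-1,4-phenylene bis(2,2-dimethylpropanoate) (dearomatised trienol, C8a configuration open) | COC1=CC2=C[C@@H](c3cc(OC(=O)C(C)(C)C)c(OC)c(OC)c3OC(=O)C(C)(C)C)COC2C(OC)=C1O | intermediate
10 | 5-[(3S)-7-hydroxy-6,8-dimethoxy-3,4-dihydro-2H-chromen-3-yl]-2,3-dimethoxy-1,4-phenylene bis(2,2-dimethylpropanoate) | COc1c(OC)c(OC(=O)C(C)(C)C)c([C@H]2COc3c(cc(OC)c(O)c3OC)C2)cc1OC(=O)C(C)(C)C | intermediate
11 | 5-[(3S)-7-hydroxy-6,8-dimethoxy-3,4-dihydro-2H-chromen-3-yl]-2,3-dimethoxybenzene-1,4-diol | COc1c(OC)c(O)c([C@H]2COc3c(cc(OC)c(O)c3OC)C2)cc1O | intermediate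
12 | 5-[(3S)-7-hydroxy-6,8-dimethoxy-3,4-dihydro-2H-chromen-3-yl]-2,3-dimethoxycyclohexa-2,5-diene-1,4-dione | COC1=C(OC)C(=O)C([C@H]2COc3c(cc(OC)c(O)c3OC)C2)=CC1=O | target

**Count**
Total step count: 6. Longest linear sequence: 5 steps (steps 1, 2, 4, 5, 6); step 3 is a one-step side branch.

**Steps most likely to fail**

1. Step 5 (proposed new method). What may go wrong:
   - proton loss from C3 of the quinone methide, or capture by a second formaldehyde, outrunning ring closure at C8a;
   - oligomerisation by quinone methide–alkene coupling;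
   - poor facial selectivity in the C–C bond formation.

   The fallback uses known chemistry, sets out from 4 and comes back at 10. Palladium-catalysed coupling of 4 with the Reformatsky reagent BrZnCH2CO2t-Bu (Pd(dba)2, P(t-Bu)3, THF) would give tert-butyl [3,4-dimethoxy-2,5-bis(2,2-dimethylpropanoyloxy)phenyl]acetate F1, and TFA would free [3,4-dimethoxy-2,5-bis(2,2-dimethylpropanoyloxy)phenyl]acetic acid F2. A Perkin condensation of F2 with purchased syringaldehyde (Ac2O, Et3N, 110 °C; the phenol is acetylated in the same pot) would give (E)-3-(4-acetoxy-3,5-dimethoxyphenyl)-2-[3,4-dimethoxy-2,5-bis(2,2-dimethylpropanoyloxy)phenyl]prop-2-enoic acid F3. Asymmetric hydrogenation with Ru(OAc)2(BINAP) (ligand antipode chosen to give S) would set C3 in (2S)-3-(4-acetoxy-3,5-dimethoxyphenyl)-2-[3,4-dimethoxy-2,5-bis(2,2-dimethylpropanoyloxy)phenyl]propanoic acid F4. BH3·SMe2 would reduce the acid to 5-[(2S)-1-(4-acetoxy-3,5-dimethoxyphenyl)-3-hydroxypropan-2-yl]-2,3-dimethoxy-1,4-phenylene bis(2,2-dimethylpropanoate) F5. NBS would brominate one of the two equivalent ring A positions next to the side chain (ring B being deactivated) to give 5-[(2S)-1-(4-acetoxy-2-bromo-3,5-dimethoxyphenyl)-3-hydroxypropan-2-yl]-2,3-dimethoxy-1,4-phenylene bis(2,2-dimethylpropanoate) F6. Intramolecular Ullmann etherification (CuI, 1,10-phenanthroline, Cs2CO3, toluene, 90 °C) would close ring C to 5-[(3S)-7-acetoxy-6,8-dimethoxy-3,4-dihydro-2H-chromen-3-yl]-2,3-dimethoxy-1,4-phenylene bis(2,2-dimethylpropanoate) F7. K2CO3 in MeOH at 0 °C would remove the acetate selectively and deliver 10.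

2. Step 4. What may go wrong: thermal or cationic polymerisation of the free vinylphenol at the reaction temperature, and competing arylation at the internal alkene carbon.

   The fallback sets out from 4 and comes back at 7. Suzuki–Miyaura vinylation of 4 with potassium vinyltrifluoroborate (PdCl2(dppf), Et3N, n-PrOH, 80 °C) would give 5-ethenyl-2,3-dimethoxy-1,4-phenylene bis(2,2-dimethylpropanoate) F8. Olefin cross-metathesis of F8 with an excess of canolol 6 (second-generation Grubbs catalyst RuCl2(=CHPh)(H2IMes)(PCy3), CH2Cl2, 40 °C) should then give the (E)-stilbene 7 at low temperature, with ethene leaving the mixture.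

3. Step 6. What may go wrong: oxidative coupling or benzylic oxidation at the free ring A phenol during the hydroquinone oxidation, and loss of stereochemical purity at C3 if the quinone meets base.

   The fallback sets out from 10 and comes back at 12. Silylation of the ring A phenol (TIPSOTf, 2,6-lutidine, CH2Cl2) would give 5-[(3S)-6,8-dimethoxy-7-{[tri(propan-2-yl)silyl]oxy}-3,4-dihydro-2H-chromen-3-yl]-2,3-dimethoxy-1,4-phenylene bis(2,2-dimethylpropanoate) F9. LiAlH4 would cleave the pivalates to 5-[(3S)-6,8-dimethoxy-7-{[tri(propan-2-yl)silyl]oxy}-3,4-dihydro-2H-chromen-3-yl]-2,3-dimethoxybenzene-1,4-diol F10. Ag2O in Et2O, now with no free phenol present, would give 5-[(3S)-6,8-dimethoxy-7-{[tri(propan-2-yl)silyl]oxy}-3,4-dihydro-2H-chromen-3-yl]-2,3-dimethoxycyclohexa-2,5-diene-1,4-dione F11. HF·pyridine in THF (acidic, no base) would remove the silyl group to give 12.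

**Further compounds**
F1 | step 5 | tert-butyl [3,4-dimethoxy-2,5-bis(2,2-dimethylpropanoyloxy)phenyl]acetate | COc1c(OC)c(OC(=O)C(C)(C)C)c(CC(=O)OC(C)(C)C)cc1OC(=O)C(C)(C)C
F2 | step 5 | [3,4-dimethoxy-2,5-bis(2,2-dimethylpropanoyloxy)phenyl]acetic acid | COc1c(OC)c(OC(=O)C(C)(C)C)c(CC(=O)O)cc1OC(=O)C(C)(C)C
F3 | step 5 | (E)-3-(4-acetoxy-3,5-dimethoxyphenyl)-2-[3,4-dimethoxy-2,5-bis(2,2-dimethylpropanoyloxy)phenyl]prop-2-enoic acid | COc1cc(/C=C(\c2cc(OC(=O)C(C)(C)C)c(OC)c(OC)c2OC(=O)C(C)(C)C)C(=O)O)cc(OC)c1OC(C)=O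
F4 | step 5 | (2S)-3-(4-acetoxy-3,5-dimethoxyphenyl)-2-[3,4-dimethoxy-2,5-bis(2,2-dimethylpropanoyloxy)phenyl]propanoic acid | COc1c(OC)c(OC(=O)C(C)(C)C)c([C@H](Cc2cc(OC)c(OC(C)=O)c(OC)c2)C(=O)O)cc1OC(=O)C(C)(C)C
F5 | step 5 | 5-[(2S)-1-(4-acetoxy-3,5-dimethoxyphenyl)-3-hydroxypropan-2-yl]-2,3-dimethoxy-1,4-phenylene bis(2,2-dimethylpropanoate) | COc1c(OC)c(OC(=O)C(C)(C)C)c([C@H](Cc2cc(OC)c(OC(C)=O)c(OC)c2)CO)cc1OC(=O)C(C)(C)C
F6 | step 5 | 5-[(2S)-1-(4-acetoxy-2-bromo-3,5-dimethoxyphenyl)-3-hydroxypropan-2-yl]-2,3-dimethoxy-1,4-phenylene bis(2,2-dimethylpropanoate) | COc1c(OC)c(OC(=O)C(C)(C)C)c([C@H](Cc2cc(OC)c(OC(C)=O)c(OC)c2Br)CO)cc1OC(=O)C(C)(C)C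
F7 | step 5 | 5-[(3S)-7-acetoxy-6,8-dimethoxy-3,4-dihydro-2H-chromen-3-yl]-2,3-dimethoxy-1,4-phenylene bis(2,2-dimethylpropanoate) | COc1c(OC)c(OC(=O)C(C)(C)C)c([C@H]2COc3c(cc(OC)c(OC(C)=O)c3OC)C2)cc1OC(=O)C(C)(C)C
F8 | step 4 | 5-ethenyl-2,3-dimethoxy-1,4-phenylene bis(2,2-dimethylpropanoate) | COc1c(OC)c(OC(=O)C(C)(C)C)c(C=C)cc1OC(=O)C(C)(C)C
F9 | step 6 | 5-[(3S)-6,8-dimethoxy-7-{[tri(propan-2-yl)silyl]oxy}-3,4-dihydro-2H-chromen-3-yl]-2,3-dimethoxy-1,4-phenylene bis(2,2-dimethylpropanoate) | COc1c(OC)c(OC(=O)C(C)(C)C)c([C@H]2COc3c(cc(OC)c(O[Si](C(C)C)(C(C)C)C(C)C)c3OC)C2)cc1OC(=O)C(C)(C)C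
F10 | step 6 | 5-[(3S)-6,8-dimethoxy-7-{[tri(propan-2-yl)silyl]oxy}-3,4-dihydro-2H-chromen-3-yl]-2,3-dimethoxybenzene-1,4-diol | COc1c(OC)c(O)c([C@H]2COc3c(cc(OC)c(O[Si](C(C)C)(C(C)C)C(C)C)c3OC)C2)cc1O
F11 | step 6 | 5-[(3S)-6,8-dimethoxy-7-{[tri(propan-2-yl)silyl]oxy}-3,4-dihydro-2H-chromen-3-yl]-2,3-dimethoxycyclohexa-2,5-diene-1,4-dione | COC1=C(OC)C(=O)C([C@H]2COc3c(cc(OC)c(O[Si](C(C)C)(C(C)C)C(C)C)c3OC)C2)=CC1=O
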